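The trans-decalin is cut at C1–C2 and C9–C10 (labdane numbering), so that ring A (C1–C5, C10) and ring B (C5–C10) both arise from one acyclic chain. The 2-hydroxyl, the quaternary methyl-bearing C10, C9 and the C8 exocyclic methylene line up as aldehyde initiator, isopropenyl relay and allylsilane terminator. One Lewis-acid Prins cascade therefore closes both rings, sets C2, C10 and C9 and places the alkene at C8(17). The precursor is an aldehyde carrying the C4/C5 stereodiad (from (S)-carvone by double alkylation and ring cleavage), the isopropenyl group, an (E)-allylsilane and the finished (E)-enoate chain.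

Key step: step 16

Remark: labdane numbering is used for the chain and the decalin (C18 = carboxyl carbon on C4, C19 = methyl on C4, C20 = methyl on C10, C17 = CH2 on C8; α = face opposite to C20). The cyclohexenone intermediates 1–9 keep carvone ring numbering, which maps onto labdane atoms as C1→C18, C2→C8, 2-CH3→C9, C3→C7, C4→C6, C5→C5, C6→C4.

Step 1
Reactants: 1 (S)-(+)-carvone
Product: 3 (5S,6R)-2,6-dimethyl-5-(prop-1-en-2-yl)cyclohex-2-en-1-one (trans-6-methylcarvone as the main epimer), via lithium dienolate of carvone 2 (not isolated)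
Conditions: LiN(i-Pr)2 (1.1 equiv), THF, −78 °C; MeI, −78 to 0 °C
Reagents that add atoms: iodomethane, CI
Why: Kinetic deprotonation at C6 gives the cross-conjugated dienolate, whose methylation (enolate alkylation) should occur mainly anti to the C5 isopropenyl group; the C6 centre becomes planar again in step 3, so the epimer ratio is immaterial.

Step 2
Reactants: 4 2-[(tert-butyldimethylsilyl)oxy]ethan-1-ol
Product: 5 2-[(tert-butyldimethylsilyl)oxy]ethyl trifluoromethanesulfonate
Conditions: Tf2O, 2,6-lutidine, CH2Cl2, −78 °C; used at once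
Reagents that add atoms: trifluoromethanesulfonic anhydride, O=S(=O)(OS(=O)(=O)C(F)(F)F)C(F)(F)F
Why: O-sulfonylation of a primary alcohol with triflic anhydride and a hindered pyridine base at low temperature should give the primary triflate cleanly.

Step 3
Reactants: 3 trans-6-methylcarvone; 5 2-[(tert-butyldimethylsilyl)oxy]ethyl trifluoromethanesulfonate
Product: 7 (5R,6R)-6-{2-[(tert-butyldimethylsilyl)oxy]ethyl}-2,6-dimethyl-5-(prop-1-en-2-yl)cyclohex-2-en-1-one, via lithium enolate of 6-methylcarvone 6 (not isolated)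
Conditions: LiN(i-Pr)2, THF, −78 to −20 °C; then 5, THF, −78 °C to rt
Reagents that add atoms: none
Why: The tetrasubstituted enolate should be C-alkylated by the highly reactive primary triflate (enolate alkylation) on the face anti to the pseudo-axial C5 isopropenyl group, which sets the quaternary labdane C4 with the oxygenated two-carbon arm trans and the methyl cis to isopropenyl.

Step 4
Reactants: 7 the 6,6-disubstituted carvone
Product: 9 (5R,6R)-6-{2-[(tert-butyldimethylsilyl)oxy]ethyl}-2-hydroxy-2,6-dimethyl-5-(prop-1-en-2-yl)cyclohexan-1-one (both C2 epimers), via lithium enolate from conjugate reduction 8 (not isolated)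
Conditions: LiBH(s-Bu)3, THF, −78 °C; then 2-(phenylsulfonyl)-3-phenyloxaziridine, −78 to −20 °C; aq. NH4Cl
Reagents that add atoms: 2-(phenylsulfonyl)-3-phenyloxaziridine, O=S(=O)(N1OC1c1ccccc1)c1ccccc1
Why: 1,4-Hydride delivery to the β-unsubstituted, carbonyl-hindered enone (conjugate reduction) gives one regiodefined enolate that is hydroxylated in situ (Davis enolate oxidation); the configuration of the new carbinol carbon is irrelevant because it becomes a ketone in step 5.

Step 5
Reactants: 9 the α-hydroxy ketone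
Product: 10 methyl (2R,3R)-2-{2-[(tert-butyldimethylsilyl)oxy]ethyl}-2-methyl-6-oxo-3-(prop-1-en-2-yl)heptanoate
Conditions: Pb(OAc)4, MeOH/benzene, 0 °C
Reagents that add atoms: methanol, CO
Why: Criegee-type oxidative cleavage of the α-ketol through its methyl hemiketal should break the C1–C2 ring bond, giving the ring carbonyl as the methyl ester on the quaternary carbon and the carbinol carbon as a methyl ketone, so the two chain ends are differentiated from the outset.

Step 6
Reactants: 10 the keto ester
Product: 13 methyl (2R,3R)-2-{2-[(tert-butyldimethylsilyl)oxy]ethyl}-2-methyl-3-(prop-1-en-2-yl)hept-6-ynoate, via kinetic lithium enolate 11 (not isolated), via diethyl enol phosphate 12 (not isolated)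
Conditions: LiN(i-Pr)2 (1.1 equiv), THF, −78 °C; ClP(O)(OEt)2, −78 °C to rt; then LiN(i-Pr)2 (2.3 equiv), THF, −78 °C to rt; H2O
Reagents that add atoms: none
Why: Kinetic deprotonation on the methyl side, O-phosphorylation and base-induced elimination of diethyl phosphate (Negishi alkyne synthesis from methyl ketones) should turn the acetyl group into a terminal alkyne, while the ester on the quaternary carbon has no α-hydrogen and is too hindered to be attacked.

Step 7
Reactants: 13 the terminal alkyne
Product: 15 dimethyl (6R,7R)-7-{2-[(tert-butyldimethylsilyl)oxy]ethyl}-7-methyl-6-(prop-1-en-2-yl)oct-2-ynedioate, via lithium acetylide 14 (not isolated)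
Conditions: LiN(i-Pr)2, THF, −78 °C; ClCO2Me, −78 to 0 °C
Reagents that add atoms: methyl chloroformate, COC(=O)Cl
Why: The acetylide formed by deprotonation is C-acylated by the chloroformate (acetylide methoxycarbonylation) to give the ynoate that carries C11.

Step 8
Reactants: 15 the ynoate; 16 (trimethylsilyl)methylmagnesium chloride
Product: 18 dimethyl (2E,6R,7R)-7-{2-[(tert-butyldimethylsilyl)oxy]ethyl}-7-methyl-6-(prop-1-en-2-yl)-3-[(trimethylsilyl)methyl]oct-2-enedioate, via alkenylcuprate adduct 17 (not isolated)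
Conditions: 16 (2.4 equiv), CuBr·SMe2 (1.2 equiv), THF, −78 °C; then 15, −78 °C; MeOH then aq. NH4Cl at −78 °C
Reagents that add atoms: none
Why: syn-Carbocupration of the ynoate (organocuprate conjugate addition to an alkynoate) at −78 °C places Me3SiCH2 on C8 cis to the copper on C9, and protonation with retention should give the (E)-enoate in which C11 is cis to C7, the geometry that later makes the C9 chain axial.

Step 9
Reactants: 18 the silylmethyl enoate
Product: 19 methyl (2R,3R,6E)-2-{2-[(tert-butyldimethylsilyl)oxy]ethyl}-8-hydroxy-2-methyl-3-(prop-1-en-2-yl)-6-[(trimethylsilyl)methyl]oct-6-enoate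
Conditions: i-Bu2AlH (2.2 equiv), CH2Cl2, −78 °C; aq. KNaC4H4O6
Reagents that add atoms: none
Why: 1,2-Reduction of the conjugated methyl ester to the allylic alcohol (aluminium hydride ester reduction) is expected to be much faster than attack on the neopentyl-type C18 ester, whose α-carbon carries three non-hydrogen substituents.

Step 10
Reactants: 19 the allylic alcohol
Product: 21 methyl (2R,3R,6E)-2-{2-[(tert-butyldimethylsilyl)oxy]ethyl}-8-chloro-2-methyl-3-(prop-1-en-2-yl)-6-[(trimethylsilyl)methyl]oct-6-enoate, via allylic mesylate 20 (not isolated)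
Conditions: MsCl, LiCl, 2,4,6-collidine, DMF, 0 °C
Reagents that add atoms: lithium chloride, [Li+].[Cl-]
Why: Mesylation followed by SN2 displacement with chloride (Collington–Meyers allylic chloride synthesis) should give the primary allylic chloride without allylic transposition and without acid that could trigger loss of silicon.

Step 11
Reactants: 21 the allylic chloride; 22 methyl acetoacetate
Product: 24 dimethyl (6E,10R,11R)-11-{2-[(tert-butyldimethylsilyl)oxy]ethyl}-11-methyl-3-oxo-10-(prop-1-en-2-yl)-7-[(trimethylsilyl)methyl]dodec-6-enedioate, via acetoacetate dianion 23 (not isolated)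
Conditions: 22, NaH, THF, 0 °C; n-BuLi, 0 °C; then 21, 0 °C to rt; aq. NH4Cl
Reagents that add atoms: none
Why: The acetoacetate dianion reacts only at its terminal γ-carbon (Weiler dianion alkylation) in an SN2 displacement of the allylic chloride, which adds C12–C15 as a β-keto ester.

Step 12
Reactants: 24 the β-keto ester
Product: 26 dimethyl (2Z,6E,10R,11R)-11-{2-[(tert-butyldimethylsilyl)oxy]ethyl}-3-[(diethoxyphosphoryl)oxy]-11-methyl-10-(prop-1-en-2-yl)-7-[(trimethylsilyl)methyl]dodeca-2,6-dienedioate, via chelated sodium enolate 25 (not isolated)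
Conditions: NaH, Et2O, 0 °C; ClP(O)(OEt)2, 0 °C
Reagents that add atoms: diethyl chlorophosphate, CCOP(=O)(Cl)OCC
Why: The chelated sodium enolate of the β-keto ester is O-phosphorylated with retention of its Z geometry (Weiler enol phosphate formation), which fixes the phosphate cis to the ester.

Step 13
Reactants: 26 the (Z)-enol phosphate
Product: 27 dimethyl (2E,6E,10R,11R)-11-{2-[(tert-butyldimethylsilyl)oxy]ethyl}-3,11-dimethyl-10-(prop-1-en-2-yl)-7-[(trimethylsilyl)methyl]dodeca-2,6-dienedioate
Conditions: Me2CuLi (from MeLi and CuI), Et2O, −78 to −45 °C; aq. NH4Cl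
Reagents that add atoms: lithium dimethylcuprate, [Li+].C[Cu-]C
Why: The cuprate replaces the enol phosphate by methyl with retention of alkene geometry (addition–elimination coupling of a β-phosphoryloxy enoate), which should give the (13E)-enoate with C16 in place.

Step 14
Reactants: 27 the silyl-protected diester
Product: 28 dimethyl (2E,6E,10R,11R)-11-(2-hydroxyethyl)-3,11-dimethyl-10-(prop-1-en-2-yl)-7-[(trimethylsilyl)methyl]dodeca-2,6-dienedioate
Conditions: HF·pyridine, pyridine, THF, 0 °C; crude product taken on at once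
Reagents that add atoms: none
Why: Buffered fluoride cleaves the primary silyl ether (fluoride-mediated desilylation) while the allyltrimethylsilane, which needs a strong electrophile to react, should survive; the γ-hydroxy ester is oxidised immediately so that it has no time to lactonise.

Step 15
Reactants: 28 the primary alcohol
Product: 29 dimethyl (2E,6E,10R,11R)-3,11-dimethyl-11-(2-oxoethyl)-10-(prop-1-en-2-yl)-7-[(trimethylsilyl)methyl]dodeca-2,6-dienedioate (acyclic aldehyde, key-step precursor)
Conditions: Dess–Martin periodinane, pyridine, CH2Cl2, 0 °C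
Reagents that add atoms: none
Why: Dess–Martin oxidation of the primary alcohol under pyridine buffering should give the aldehyde, which has no stereocentre α to the carbonyl, without touching the allylsilane or the alkenes.

Step 16
Reactants: 29 the acyclic aldehyde
Product: 31 dimethyl ester of the 2-epi target (trans-decalin with 2α-OH equatorial, 4α-CO2Me, 4β-CH3, 5α-H, 10β-CH3, 9α axial side chain, 8(17)-methylene, 13E-enoate), via monocyclic C10 cation 30 (not isolated)
Conditions: SnCl4 (1.5 equiv), CH2Cl2 (0.005 M), −78 °C; aq. NaHCO3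
Reagents that add atoms: none
Why: SnCl4 complexes the aldehyde, C1 of the isopropenyl group attacks C2 and the charge that develops at C10 is taken by C9 of the allylsilane, after which chloride removes Me3Si to leave the C8(17) exocyclic alkene; the closest known reaction type is the Lewis-acid carbonyl-initiated (Prins) cation–olefin bicyclisation with allylsilane termination. Ring A closes 6-endo with respect to the C1=C10 alkene (C1–C2 bond) and ring B closes 6-endo with respect to the C8=C9 alkene (C9–C10 bond). C10 is set by anti addition across C1=C10 in a chair–chair array in which C6 and C9 are both equatorial on ring A, which with the preset C5 gives the trans fusion and, with the preset C4, leaves the C19 methyl axial and the ester equatorial. C9 is set by the alkene geometry, since C11 is cis to C7 and therefore ends axial (α), and C2 is set by the tin-bound oxygen taking the equatorial position away from the two syn-axial methyl groups. The step needs capture of the C10 cation to be faster than proton loss from it and than intermolecular allyl transfer to the aldehyde; this is secured because the allylsilane is the strongest π-nucleophile and closes a six-membered chair onto C10, its direct addition to C2 would need an eight-membered ring, the enoate alkene is deactivated, and high dilution at −78 °C with a non-basic chloride Lewis acid disfavours both side reactions.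

Step 17
Reactants: 31 the 2α-alcohol
Product: 32 dimethyl ester of the 2-oxo decalin (C2 ketone, all other centres as in 31)
Conditions: Dess–Martin periodinane, pyridine, CH2Cl2, rt
Reagents that add atoms: none
Why: Dess–Martin oxidation should convert the equatorial secondary alcohol into the C2 ketone; both flanking carbons are CH2 groups, so nothing can epimerise.

Step 18
Reactants: 32 the C2 ketone
Product: 33 dimethyl ester of the target (2β-OH axial)
Conditions: NaBH4, MeOH, −20 to 0 °C
Reagents that add atoms: none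
Why: Hydride addition to the ketone (borohydride reduction) should occur from the α-face, because the β-face is blocked by the two syn-axial methyl groups on C4 and C10, and so gives the axial 2β-alcohol.

Step 19
Reactants: 33 the dimethyl ester
Product: 34 CNP0086784.6, (13E)-2β-hydroxy-9βH-labda-8(17),13-diene-15,18-dioic acid
Conditions: KOH, ethylene glycol/H2O, 120 °C; then aq. HCl to pH 3
Reagents that add atoms: potassium hydroxide, [K+].[OH-]
Why: Saponification (BAc2 ester hydrolysis) cleaves the unhindered enoate ester quickly and, under forcing aqueous glycol conditions, also the hindered equatorial C18 ester; the 2β-hydroxyl is trans to the C4 carboxyl and cannot lactonise, and neither the exocyclic alkene nor the enoate carboxylate should isomerise in hydroxide.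

Compound list

1 | (S)-(+)-carvone, (5S)-2-methyl-5-(prop-1-en-2-yl)cyclohex-2-en-1-one | CC1=CC[C@@H](CC1=O)C(C)=C | starting material
2 | lithium dienolate of carvone (C1–O, C1=C6; not isolated) | [Li+].CC1=CC[C@@H](C=C1[O-])C(C)=C | intermediate
3 | (5S,6R)-2,6-dimethyl-5-(prop-1-en-2-yl)cyclohex-2-en-1-one (trans-6-methylcarvone) | CC1=CC[C@H](C(C)=C)[C@@H](C)C1=O | intermediate
4 | 2-[(tert-butyldimethylsilyl)oxy]ethan-1-ol | CC(C)(C)[Si](C)(C)OCCO | starting material
5 | 2-[(tert-butyldimethylsilyl)oxy]ethyl trifluoromethanesulfonate | CC(C)(C)[Si](C)(C)OCCOS(=O)(=O)C(F)(F)F | intermediate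
6 | lithium enolate of 6-methylcarvone (C1–O, C1=C6; not isolated) | [Li+].CC1=CC[C@H](C(C)=C)C(C)=C1[O-] | intermediate
7 | (5R,6R)-6-{2-[(tert-butyldimethylsilyl)oxy]ethyl}-2,6-dimethyl-5-(prop-1-en-2-yl)cyclohex-2-en-1-one (arm trans, methyl cis to isopropenyl) | CC1=CC[C@H](C(C)=C)[C@@](C)(CCO[Si](C)(C)C(C)(C)C)C1=O | intermediate
8 | lithium enolate from conjugate reduction of 7 (C1–O, C1=C2; not isolated) | [Li+].CC1=C([O-])[C@](C)(CCO[Si](C)(C)C(C)(C)C)[C@@H](C(C)=C)CC1 | intermediate
9 | (5R,6R)-6-{2-[(tert-butyldimethylsilyl)oxy]ethyl}-2-hydroxy-2,6-dimethyl-5-(prop-1-en-2-yl)cyclohexan-1-one (both C2 epimers) | CC1(O)CC[C@H](C(C)=C)[C@@](C)(CCO[Si](C)(C)C(C)(C)C)C1=O | intermediate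
10 | methyl (2R,3R)-2-{2-[(tert-butyldimethylsilyl)oxy]ethyl}-2-methyl-6-oxo-3-(prop-1-en-2-yl)heptanoate | CC(=O)CC[C@H](C(C)=C)[C@@](C)(CCO[Si](C)(C)C(C)(C)C)C(=O)OC | intermediate
11 | kinetic (terminal) lithium enolate of 10 (not isolated) | [Li+].C=C([O-])CC[C@H](C(C)=C)[C@@](C)(CCO[Si](C)(C)C(C)(C)C)C(=O)OC | intermediate
12 | diethyl enol phosphate of 10 (terminal alkene; not isolated) | C=C(OP(=O)(OCC)OCC)CC[C@H](C(C)=C)[C@@](C)(CCO[Si](C)(C)C(C)(C)C)C(=O)OC | intermediate
13 | methyl (2R,3R)-2-{2-[(tert-butyldimethylsilyl)oxy]ethyl}-2-methyl-3-(prop-1-en-2-yl)hept-6-ynoate | C#CCC[C@H](C(C)=C)[C@@](C)(CCO[Si](C)(C)C(C)(C)C)C(=O)OC | intermediate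
14 | lithium acetylide of 13 (not isolated) | [Li+].[C-]#CCC[C@H](C(C)=C)[C@@](C)(CCO[Si](C)(C)C(C)(C)C)C(=O)OC | intermediate
15 | dimethyl (6R,7R)-7-{2-[(tert-butyldimethylsilyl)oxy]ethyl}-7-methyl-6-(prop-1-en-2-yl)oct-2-ynedioate | COC(=O)C#CCC[C@H](C(C)=C)[C@@](C)(CCO[Si](C)(C)C(C)(C)C)C(=O)OC | intermediate
16 | (trimethylsilyl)methylmagnesium chloride | C[Si](C)(C)C[Mg]Cl | starting material
17 | alkenylcuprate adduct of 15 (copper on C9 cis to CH2SiMe3; not isolated) | COC(=O)/C([Cu-]C[Si](C)(C)C)=C(/C[Si](C)(C)C)\CC[C@H](C(C)=C)[C@@](C)(CCO[Si](C)(C)C(C)(C)C)C(=O)OC.[Mg+]Cl | intermediate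
18 | dimethyl (2E,6R,7R)-7-{2-[(tert-butyldimethylsilyl)oxy]ethyl}-7-methyl-6-(prop-1-en-2-yl)-3-[(trimethylsilyl)methyl]oct-2-enedioate | COC(=O)/C=C(/C[Si](C)(C)C)\CC[C@H](C(C)=C)[C@@](C)(CCO[Si](C)(C)C(C)(C)C)C(=O)OC | intermediate
19 | methyl (2R,3R,6E)-2-{2-[(tert-butyldimethylsilyl)oxy]ethyl}-8-hydroxy-2-methyl-3-(prop-1-en-2-yl)-6-[(trimethylsilyl)methyl]oct-6-enoate | OC/C=C(/C[Si](C)(C)C)\CC[C@H](C(C)=C)[C@@](C)(CCO[Si](C)(C)C(C)(C)C)C(=O)OC | intermediate
20 | allylic mesylate of 19 (not isolated) | CS(=O)(=O)OC/C=C(/C[Si](C)(C)C)\CC[C@H](C(C)=C)[C@@](C)(CCO[Si](C)(C)C(C)(C)C)C(=O)OC | intermediate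
21 | methyl (2R,3R,6E)-2-{2-[(tert-butyldimethylsilyl)oxy]ethyl}-8-chloro-2-methyl-3-(prop-1-en-2-yl)-6-[(trimethylsilyl)methyl]oct-6-enoate | ClC/C=C(/C[Si](C)(C)C)\CC[C@H](C(C)=C)[C@@](C)(CCO[Si](C)(C)C(C)(C)C)C(=O)OC | intermediate
22 | methyl acetoacetate | COC(=O)CC(C)=O | starting material
23 | sodium lithium dianion of methyl acetoacetate (not isolated) | [Li+].[Na+].COC([O-])=CC([O-])=C | intermediate
24 | dimethyl (6E,10R,11R)-11-{2-[(tert-butyldimethylsilyl)oxy]ethyl}-11-methyl-3-oxo-10-(prop-1-en-2-yl)-7-[(trimethylsilyl)methyl]dodec-6-enedioate | COC(=O)CC(=O)CC/C=C(/C[Si](C)(C)C)\CC[C@H](C(C)=C)[C@@](C)(CCO[Si](C)(C)C(C)(C)C)C(=O)OC | intermediate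
25 | chelated sodium (Z)-enolate of 24 (not isolated) | [Na+].COC(=O)/C=C(\[O-])CC/C=C(/C[Si](C)(C)C)\CC[C@H](C(C)=C)[C@@](C)(CCO[Si](C)(C)C(C)(C)C)C(=O)OC | intermediate
26 | dimethyl (2Z,6E,10R,11R)-11-{2-[(tert-butyldimethylsilyl)oxy]ethyl}-3-[(diethoxyphosphoryl)oxy]-11-methyl-10-(prop-1-en-2-yl)-7-[(trimethylsilyl)methyl]dodeca-2,6-dienedioate | COC(=O)/C=C(\OP(=O)(OCC)OCC)CC/C=C(/C[Si](C)(C)C)\CC[C@H](C(C)=C)[C@@](C)(CCO[Si](C)(C)C(C)(C)C)C(=O)OC | intermediate
27 | dimethyl (2E,6E,10R,11R)-11-{2-[(tert-butyldimethylsilyl)oxy]ethyl}-3,11-dimethyl-10-(prop-1-en-2-yl)-7-[(trimethylsilyl)methyl]dodeca-2,6-dienedioate | COC(=O)/C=C(C)/CC/C=C(/C[Si](C)(C)C)\CC[C@H](C(C)=C)[C@@](C)(CCO[Si](C)(C)C(C)(C)C)C(=O)OC | intermediate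
28 | dimethyl (2E,6E,10R,11R)-11-(2-hydroxyethyl)-3,11-dimethyl-10-(prop-1-en-2-yl)-7-[(trimethylsilyl)methyl]dodeca-2,6-dienedioate | COC(=O)/C=C(C)/CC/C=C(/C[Si](C)(C)C)\CC[C@H](C(C)=C)[C@@](C)(CCO)C(=O)OC | intermediate
29 | dimethyl (2E,6E,10R,11R)-3,11-dimethyl-11-(2-oxoethyl)-10-(prop-1-en-2-yl)-7-[(trimethylsilyl)methyl]dodeca-2,6-dienedioate (key-step precursor) | COC(=O)/C=C(C)/CC/C=C(/C[Si](C)(C)C)\CC[C@H](C(C)=C)[C@@](C)(CC=O)C(=O)OC | intermediate
30 | monocyclic C10 cation with ring A closed and the C2 oxygen bound to tin (not isolated) | COC(=O)/C=C(C)/CC/C=C(/C[Si](C)(C)C)\CC[C@@H]1[C+](C)C[C@@H](O[Sn-](Cl)(Cl)(Cl)Cl)C[C@@]1(C)C(=O)OC | intermediate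
31 | dimethyl (13E)-2α-hydroxy-9βH-labda-8(17),13-diene-15,18-dioate (2α-OH equatorial, 4α-CO2Me, 4β-CH3, 5α-H, 10β-CH3, 9α side chain) | C=C1CC[C@@H]2[C@](C)(C[C@@H](O)C[C@@]2(C)C(=O)OC)[C@@H]1CC/C(C)=C/C(=O)OC | intermediate
32 | dimethyl (13E)-2-oxo-9βH-labda-8(17),13-diene-15,18-dioate | C=C1CC[C@@H]2[C@](C)(CC(=O)C[C@@]2(C)C(=O)OC)[C@@H]1CC/C(C)=C/C(=O)OC | intermediate
33 | dimethyl (13E)-2β-hydroxy-9βH-labda-8(17),13-diene-15,18-dioate (2β-OH axial) | C=C1CC[C@@H]2[C@](C)(C[C@H](O)C[C@@]2(C)C(=O)OC)[C@@H]1CC/C(C)=C/C(=O)OC | intermediate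
34 | CNP0086784.6, (13E)-2β-hydroxy-9βH-labda-8(17),13-diene-15,18-dioic acid | C=C1CC[C@@H]2[C@](C)(C[C@H](O)C[C@@]2(C)C(=O)O)[C@@H]1CC/C(C)=C/C(=O)O | target

Total step count: 19. Longest linear sequence: 18 steps (steps 1 and 3–19, from 1 to 34); step 2 is a one-step side branch.

Steps most likely to fail

Step 16. Proton loss from the C10 cation, or intermolecular allyl transfer to the tin-bound aldehyde, may outrun ring B closure. The fallback changes the initiator from the free aldehyde to a cyclic acetal and sets out from 29. Propane-1,3-diol, HC(OMe)3 and PPTS in CH2Cl2 should give the 1,3-dioxane acetal F1. TiCl4 in CH2Cl2 at −78 °C then opens the acetal to an oxocarbenium ion that triggers the same chair–chair bicyclisation with allylsilane termination and should give the 2α-(3-hydroxypropoxy) decalin diester F2. Dess–Martin oxidation of the primary alcohol gives the β-alkoxy aldehyde F3, and β-elimination with piperidinium acetate releases the free 2α-alcohol, so the route is rejoined at 31.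

Step 3. C-alkylation of the hindered tetrasubstituted enolate may be slow, so that O-alkylation or decomposition of the triflate takes over, or facial selectivity may erode. The fallback uses an activated electrophile and adjusts the oxidation level afterwards; it sets out from 3. The enolate (LiN(i-Pr)2, THF, −78 °C) is alkylated with methyl bromoacetate, again anti to isopropenyl, to give the keto ester F4. LiAlH4 in Et2O reduces both the ester and the enone carbonyl to the diol F5. TBSCl and imidazole silylate only the primary hydroxyl to give the monosilyl ether F6, and MnO2 reoxidises the allylic alcohol, so the route is rejoined at 7.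

Step 9. Hydride may also be delivered to the C18 ester (over-reduction). The fallback never brings C11 to the ester oxidation level and sets out from 13. The lithium acetylide is trapped with paraformaldehyde to give the propargylic alcohol F7. Alkoxide-directed syn-carbomagnesiation with Me3SiCH2MgCl and catalytic Fe(acac)3 in THF at 0 °C places the silylmethyl group on C8 and, after protonation, should give the (E)-allylic alcohol directly, so the route is rejoined at 19.

Further compounds

F1 | step 16 | 1,3-dioxane acetal of aldehyde 29 | COC(=O)/C=C(C)/CC/C=C(/C[Si](C)(C)C)\CC[C@H](C(C)=C)[C@@](C)(CC1OCCCO1)C(=O)OC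
F2 | step 16 | 2α-(3-hydroxypropoxy) analogue of 31 | C=C1CC[C@@H]2[C@](C)(C[C@@H](OCCCO)C[C@@]2(C)C(=O)OC)[C@@H]1CC/C(C)=C/C(=O)OC
F3 | step 16 | 2α-(3-oxopropoxy) analogue of 31 | C=C1CC[C@@H]2[C@](C)(C[C@@H](OCCC=O)C[C@@]2(C)C(=O)OC)[C@@H]1CC/C(C)=C/C(=O)OC
F4 | step 3 | methyl 2-[(1R,6R)-1,3-dimethyl-2-oxo-6-(prop-1-en-2-yl)cyclohex-3-en-1-yl]acetate | CC1=CC[C@H](C(C)=C)[C@@](C)(CC(=O)OC)C1=O
F5 | step 3 | (5R,6R)-6-(2-hydroxyethyl)-2,6-dimethyl-5-(prop-1-en-2-yl)cyclohex-2-en-1-ol (both C1 epimers) | CC1=CC[C@H](C(C)=C)[C@@](C)(CCO)C1O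
F6 | step 3 | (5R,6R)-6-{2-[(tert-butyldimethylsilyl)oxy]ethyl}-2,6-dimethyl-5-(prop-1-en-2-yl)cyclohex-2-en-1-ol (both C1 epimers) | CC1=CC[C@H](C(C)=C)[C@@](C)(CCO[Si](C)(C)C(C)(C)C)C1O
F7 | step 9 | methyl (2R,3R)-2-{2-[(tert-butyldimethylsilyl)oxy]ethyl}-8-hydroxy-2-methyl-3-(prop-1-en-2-yl)oct-6-ynoate | OCC#CCC[C@H](C(C)=C)[C@@](C)(CCO[Si](C)(C)C(C)(C)C)C(=O)OC
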